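The oxolane ring is cut at C2–C3 and C4–C5: O1 with its two benzylic carbons C2 and C5 is a latent diaryl carbonyl ylide, and C3–C4 with the two cis methyl groups is a Z-alkene. The key step is a [3+2] cycloaddition of the ylide, released by photoredox C–C scission of a trans-2,3-diaryloxirane, to (5S)-5-(d-menthyloxy)furan-2(5H)-one; it closes the ring and sets all four ring stereocentres at once. The phenol is carried as a mesylate, which polarises the ylide and so fixes the regiochemistry, while the menthyloxy acetal fixes the face. The lactone and acetal carbons are then reduced to the two methyl groups.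

Key step: step 4

Remark: the oxolane is numbered O1, C2 (bearing the 4-hydroxy-3,5-dimethoxyphenyl group), C3, C4, C5 (bearing the 3,4-dimethoxyphenyl group). The target is (2R,3R,4S,5S): aryl groups cis to each other, methyl groups cis to each other, each aryl trans to its neighbouring methyl. 5-Hydroxyfuran-2(5H)-one and (+)-menthol are taken as commercial.

Step 1
Reactants: 1 syringaldehyde (4-hydroxy-3,5-dimethoxybenzaldehyde)
Product: 2 4-formyl-2,6-dimethoxyphenyl methanesulfonate
Conditions: MsCl, Et3N, CH2Cl2, 0 °C to rt
Reagents that add atoms: methanesulfonyl chloride, CS(=O)(=O)Cl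
Why: Base-mediated O-sulfonylation of the phenol is fast and chemoselective, and the mesylate both protects the phenol and turns this aryl ring into the electron-poor partner needed in step 4.

Step 2
Reactants: 3 3,4-dimethoxybenzyl bromide; 4 tetrahydrothiophene; 2 4-formyl-2,6-dimethoxyphenyl methanesulfonate
Product: 7 trans-2-(3,4-dimethoxyphenyl)-3-[3,5-dimethoxy-4-(methylsulfonyloxy)phenyl]oxirane (racemic), via sulfonium bromide 5 (not isolated), via sulfonium ylide 6 (not isolated)
Conditions: 3, 4 (1.2 equiv), MeCN, rt; then 2, Cs2CO3, rt; purification on Et3N-deactivated SiO2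
Reagents that add atoms: none
Why: Alkylation of the sulfide gives the benzylsulfonium salt, whose semi-stabilised ylide should epoxidise the aldehyde in a Corey–Chaykovsky-type reaction, reversible betaine formation favouring the trans oxirane; the two new stereocentres are racemic and are erased when the ring opens in step 4.

Step 3
Reactants: 8 5-hydroxyfuran-2(5H)-one; 9 (+)-menthol, (1S,2R,5S)
Product: 10 (5S)-5-[(1S,2R,5S)-menthyloxy]furan-2(5H)-one
Conditions: camphorsulfonic acid (cat.), toluene, reflux, Dean–Stark; crystallisation from petroleum ether, mother liquor re-equilibrated with the acid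
Reagents that add atoms: none
Why: Acid-catalysed acetalisation of the lactol gives both C5 epimers, which interconvert under acid, and the (5S) epimer of the d-menthyl series should be collected by crystallisation (crystallisation-induced diastereomer transformation), so the acetal stereocentre is set by the menthol.

Step 4
Reactants: 7 trans-2-(3,4-dimethoxyphenyl)-3-[3,5-dimethoxy-4-(methylsulfonyloxy)phenyl]oxirane; 10 (5S)-5-[(1S,2R,5S)-menthyloxy]furan-2(5H)-one
Product: 12 (3S,3aR,4R,6S,6aS)-6-(3,4-dimethoxyphenyl)-4-[3,5-dimethoxy-4-(methylsulfonyloxy)phenyl]-3-[(1S,2R,5S)-menthyloxy]tetrahydro-1H,3H-furo[3,4-c]furan-1-one (cis-fused, both aryl groups trans to the lactone ring), via carbonyl ylide 11 (not isolated)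
Conditions: 10 (2.5 equiv), 4-mesityl-2,6-di(p-tolyl)pyrylium tetrafluoroborate (5 mol %), CH2Cl2, blue LEDs (450 nm), rt, N2; chromatography
Reagents that add atoms: none
Why: The excited pyrylium salt should oxidise the dimethoxyphenyl ring of 7, the oxirane C–C bond of the radical cation breaks and back electron transfer gives the planar W-shaped carbonyl ylide 11 with both aryl groups exo, which adds suprafacially as the 4π component across the C3=C4 bond of 10 in a concerted, asynchronous 1,3-dipolar cycloaddition; the closest known reaction type is the photoredox-triggered carbonyl ylide [3+2] cycloaddition of 2,3-diaryloxiranes with electron-poor alkenes. The oxolane ring is closed by this intermolecular [3+2] (π4s+π2s) cycloaddition, both C–C bonds forming on one face of the ylide and one face of the alkene. C3a and C6a of 12 (later C3 and C4 of the target) come out cis because the Z-alkene is held in the furanone ring, and their absolute configuration is set by attack on the face of 10 anti to the menthyloxy group at C5. C4 and C6 of 12 come out cis to each other from the W geometry of 11 and trans to the lactone from the exo approach, in which the lactone points away from the ylide oxygen and the flanking aryl rings. The step needs regioselectivity, because the reverse orientation leads to the enantiomeric series: the mesyloxy-dimethoxyphenyl ring is electron-poor and the dimethoxyphenyl ring electron-rich, so 11 is polarised with carbanion character at the former carbon, which should bond to the electrophilic β-carbon C4 of 10, and oxocarbenium character at the latter, which bonds to the α-carbon C3. The minor regioisomer and any endo adduct are removed by chromatography.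

Step 5
Reactants: 12 cycloadduct
Product: 13 4-[(2R,3S,4R,5S)-5-(3,4-dimethoxyphenyl)-3,4-bis(hydroxymethyl)oxolan-2-yl]-2,6-dimethoxyphenyl methanesulfonate
Conditions: LiBH4, THF, 0 °C to rt; aq. NH4Cl
Reagents that add atoms: none
Why: Hydride reduction of the lactone opens the ring to a hemiacetal alkoxide that expels menthoxide, and the aldehydes so formed are reduced at once, so both carbons end as CH2OH without touching a stereocentre, while LiBH4 should leave the aryl mesylate intact.

Step 6
Reactants: 13 diol
Product: 14 4-[(2R,3S,4R,5S)-5-(3,4-dimethoxyphenyl)-3,4-bis(methylsulfonyloxymethyl)oxolan-2-yl]-2,6-dimethoxyphenyl methanesulfonate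
Conditions: MsCl (3 equiv), Et3N, CH2Cl2, −10 to 0 °C
Reagents that add atoms: methanesulfonyl chloride, CS(=O)(=O)Cl
Why: Sulfonylation of the two primary alcohols with MsCl/Et3N is fast at low temperature, so bis-mesylation should outrun cyclisation of a monomesylate to the bicyclic ether, and no stereocentre is involved.

Step 7
Reactants: 14 trimesylate
Product: 15 4-[(2R,3R,4S,5S)-5-(3,4-dimethoxyphenyl)-3,4-dimethyloxolan-2-yl]-2,6-dimethoxyphenol (target)
Conditions: LiAlH4 (excess), THF, 0 °C then reflux; Rochelle salt work-up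
Reagents that add atoms: none
Why: LiAlH4 should displace the two primary mesylates by SN2 attack of hydride at carbon (C–O cleavage) to give the two methyl groups and cleave the aryl mesylate by attack at sulfur (S–O cleavage) to free the phenol, with no stereocentre involved.

Compound list
1 | syringaldehyde (4-hydroxy-3,5-dimethoxybenzaldehyde) | COc1cc(C=O)cc(OC)c1O | starting material
2 | 4-formyl-2,6-dimethoxyphenyl methanesulfonate | COc1cc(C=O)cc(OC)c1OS(C)(=O)=O | intermediate
3 | 3,4-dimethoxybenzyl bromide | COc1ccc(CBr)cc1OC | starting material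
4 | tetrahydrothiophene | C1CCSC1 | starting material
5 | 1-(3,4-dimethoxybenzyl)tetrahydrothiophenium bromide (not isolated) | COc1ccc(C[S+]2CCCC2)cc1OC.[Br-] | intermediate
6 | (3,4-dimethoxybenzylidene)tetrahydrothiophenium ylide (not isolated) | COc1ccc([CH-][S+]2CCCC2)cc1OC | intermediate
7 | trans-2-(3,4-dimethoxyphenyl)-3-[3,5-dimethoxy-4-(methylsulfonyloxy)phenyl]oxirane, racemic (one enantiomer drawn) | COc1ccc([C@@H]2O[C@H]2c3cc(OC)c(OS(C)(=O)=O)c(OC)c3)cc1OC | intermediate
8 | 5-hydroxyfuran-2(5H)-one | O=C1C=CC(O)O1 | starting material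
9 | (+)-menthol, (1S,2R,5S)-2-isopropyl-5-methylcyclohexanol | CC(C)[C@H]1CC[C@H](C)C[C@@H]1O | starting material
10 | (5S)-5-[(1S,2R,5S)-menthyloxy]furan-2(5H)-one | O=C1C=C[C@@H](O[C@H]2C[C@@H](C)CC[C@@H]2C(C)C)O1 | intermediate
11 | W-shaped carbonyl ylide from 7, both aryl groups exo (not isolated) | COc1ccc(/C=[O+]/[CH-]c2cc(OC)c(OS(C)(=O)=O)c(OC)c2)cc1OC | intermediate
12 | (3S,3aR,4R,6S,6aS)-6-(3,4-dimethoxyphenyl)-4-[3,5-dimethoxy-4-(methylsulfonyloxy)phenyl]-3-[(1S,2R,5S)-menthyloxy]tetrahydro-1H,3H-furo[3,4-c]furan-1-one | COc1ccc([C@H]2O[C@@H](c4cc(OC)c(OS(C)(=O)=O)c(OC)c4)[C@H]3[C@@H]2C(=O)O[C@@H]3O[C@H]5C[C@@H](C)CC[C@@H]5C(C)C)cc1OC | intermediate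
13 | 4-[(2R,3S,4R,5S)-5-(3,4-dimethoxyphenyl)-3,4-bis(hydroxymethyl)oxolan-2-yl]-2,6-dimethoxyphenyl methanesulfonate | COc1ccc([C@H]2O[C@@H](c3cc(OC)c(OS(C)(=O)=O)c(OC)c3)[C@H](CO)[C@@H]2CO)cc1OC | intermediate
14 | 4-[(2R,3S,4R,5S)-5-(3,4-dimethoxyphenyl)-3,4-bis(methylsulfonyloxymethyl)oxolan-2-yl]-2,6-dimethoxyphenyl methanesulfonate | COc1ccc([C@H]2O[C@@H](c3cc(OC)c(OS(C)(=O)=O)c(OC)c3)[C@H](COS(C)(=O)=O)[C@@H]2COS(C)(=O)=O)cc1OC | intermediate
15 | 4-[(2R,3R,4S,5S)-5-(3,4-dimethoxyphenyl)-3,4-dimethyloxolan-2-yl]-2,6-dimethoxyphenol | COc1ccc([C@H]2O[C@@H](c3cc(OC)c(O)c(OC)c3)[C@H](C)[C@@H]2C)cc1OC | target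

Total step count: 7. Longest linear sequence: 6 steps (steps 1, 2, 4, 5, 6, 7 from syringaldehyde).

Steps most likely to fail

Step 4. Kinetic control may be incomplete: endo approach of the furanone or a non-W ylide geometry would give epimers at the two aryl-bearing carbons, and a weakly polarised ylide would erode regioselectivity. The epimers still carry the correct configuration at the two future methyl-bearing carbons, so the fallback replaces kinetic control by thermodynamic control of the benzylic centres. From 7 and 10, the C4,C6-bis-epimeric (endo) adduct F1 is reduced with LiBH4 to the all-cis diol F2, mesylated to the trimesylate F3 and reduced with LiAlH4 to the all-cis phenol F4. BF3·OEt2 in CH2Cl2 at 0 °C then ionises the benzylic C–O bonds reversibly (p-quinone methide or benzylic cation), and reclosure should place each aryl trans to its neighbouring methyl, which returns to the route at 15. Mixed exo/endo material can be carried through and equilibrated in the same way.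

Step 7. Once the phenoxide is unmasked at reflux, the benzylic C2–O bond may be hydrogenolysed through a quinone methide, or hydride may attack sulfur of an alkyl mesylate and return an alcohol. The fallback separates the two events: from 14, LiBHEt3 (THF, 0 °C to rt) reduces only the two primary mesylates to give the aryl mesylate of the target F5, and KOH in MeOH/H2O at 60 °C then cleaves the aryl mesylate to return at 15.

Step 2. The base may hydrolyse the aryl mesylate, and the electron-rich oxirane may rearrange (Meinwald) on isolation. The fallback is olefination and neutral epoxidation: from 3, Arbuzov reaction with P(OEt)3 gives diethyl (3,4-dimethoxybenzyl)phosphonate F6; Horner–Wadsworth–Emmons olefination with 2 (NaH, THF) gives the (E)-stilbene F7; epoxidation with dimethyldioxirane in acetone at 0 °C returns to the route at 7.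

Further compounds
F1 | step 4 | (3S,3aR,4S,6R,6aS)-6-(3,4-dimethoxyphenyl)-4-[3,5-dimethoxy-4-(methylsulfonyloxy)phenyl]-3-[(1S,2R,5S)-menthyloxy]tetrahydro-1H,3H-furo[3,4-c]furan-1-one (endo adduct) | COc1ccc([C@@H]2O[C@H](c4cc(OC)c(OS(C)(=O)=O)c(OC)c4)[C@H]3[C@@H]2C(=O)O[C@@H]3O[C@H]5C[C@@H](C)CC[C@@H]5C(C)C)cc1OC
F2 | step 4 | 4-[(2S,3S,4R,5R)-5-(3,4-dimethoxyphenyl)-3,4-bis(hydroxymethyl)oxolan-2-yl]-2,6-dimethoxyphenyl methanesulfonate (all-cis diol) | COc1ccc([C@@H]2O[C@H](c3cc(OC)c(OS(C)(=O)=O)c(OC)c3)[C@H](CO)[C@@H]2CO)cc1OC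
F3 | step 4 | 4-[(2S,3S,4R,5R)-5-(3,4-dimethoxyphenyl)-3,4-bis(methylsulfonyloxymethyl)oxolan-2-yl]-2,6-dimethoxyphenyl methanesulfonate (all-cis trimesylate) | COc1ccc([C@@H]2O[C@H](c3cc(OC)c(OS(C)(=O)=O)c(OC)c3)[C@H](COS(C)(=O)=O)[C@@H]2COS(C)(=O)=O)cc1OC
F4 | step 4 | 4-[(2S,3R,4S,5R)-5-(3,4-dimethoxyphenyl)-3,4-dimethyloxolan-2-yl]-2,6-dimethoxyphenol (all-cis phenol, 2,5-bis-epimer of the target) | COc1ccc([C@@H]2O[C@H](c3cc(OC)c(O)c(OC)c3)[C@H](C)[C@@H]2C)cc1OC
F5 | step 7 | 4-[(2R,3R,4S,5S)-5-(3,4-dimethoxyphenyl)-3,4-dimethyloxolan-2-yl]-2,6-dimethoxyphenyl methanesulfonate | COc1ccc([C@H]2O[C@@H](c3cc(OC)c(OS(C)(=O)=O)c(OC)c3)[C@H](C)[C@@H]2C)cc1OC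
F6 | step 2 | diethyl (3,4-dimethoxybenzyl)phosphonate | CCOP(=O)(Cc1ccc(OC)c(OC)c1)OCC
F7 | step 2 | 4-[(E)-2-(3,4-dimethoxyphenyl)ethenyl]-2,6-dimethoxyphenyl methanesulfonate | COc1ccc(/C=C/c2cc(OC)c(OS(C)(=O)=O)c(OC)c2)cc1OC
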